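**Retrosynthetic overview**

1. Labdane numbering is used throughout. The C19 p-coumarate ester and the C13(16),14-diene (ethylene enyne metathesis of a C13 alkyne) are made last; the 8α-OH and C17 come from a C8 ketone by methylenation, α-face epoxidation and hydride opening.
2. Ring A is cut at C1–C2 and C4–C5. Both bonds are made as C=C bonds in one pot by a [3+3] Wittig/Horner–Wadsworth–Emmons annulation of a ring B keto aldehyde with a C2–C3–C4(+C19) phosphonium–phosphonate; C18, the axial C19 ester and 5α-H then follow from reductive methylation of the C4=C5 ester.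
3. Enabling feature: C1 and C5 are both bonded to the quaternary C10 (which carries C20). Ring B can therefore hold C1 as a formyl group and C5 as a ring ketone in a 1,3-dicarbonyl that cannot enolise between the two carbonyls, a 1,3-dielectrophile that matches the 1,3-dinucleophile C2/C4.
4. Ring B is made first, from a flat arene: dearomatisation of 4-methoxy-2-methylphenol to a quinone monoketal, then a copper-catalysed asymmetric conjugate addition with formaldehyde trapping that sets C9 and C10. Order of rings: B, then A.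

Key step: step 6

Assumption: in step 3 the ligand enantiomer is the one whose copper complex delivers the alkyl group to the enone face that gives the (3R) adduct; if the sense of induction is the opposite, the mirror-image ligand is used.

**Route**

Step 1
Reactants: 1 4-methoxy-2-methylphenol
Product: 2 4,4-dimethoxy-2-methylcyclohexa-2,5-dien-1-one
Conditions: PhI(OAc)2 (1.1 equiv), MeOH, 0 °C
Reagents that add atoms: methanol, CO
Why: Oxidative dearomatisation of a para-methoxyphenol with a hypervalent iodine reagent in methanol should give the quinone monoketal, which turns the flat arene into ring B carrying the C5 carbonyl, the masked C8 ketone and the C20 methyl group; no stereocentre is formed.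

Step 2
Reactants: 2 4,4-dimethoxy-2-methylcyclohexa-2,5-dien-1-one
Product: 3 4,4-dimethoxy-2-methylcyclohex-2-en-1-one
Conditions: H2 (1 atm), RhCl(PPh3)3 (5 mol %), benzene, rt
Reagents that add atoms: none
Why: Homogeneous hydrogenation with Wilkinson's catalyst should reduce only the unhindered disubstituted C6=C7 bond of the cross-conjugated dienone, as it does in steroidal 1,4-dien-3-ones, and leave the methyl-substituted enone C9=C10 for the conjugate addition.

Step 3
Reactants: 3 4,4-dimethoxy-2-methylcyclohex-2-en-1-one; 4 2-(2-bromoethyl)-1,3-dioxolane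
Product: 6 (2S,3R)-3-[2-(1,3-dioxolan-2-yl)ethyl]-2-(hydroxymethyl)-4,4-dimethoxy-2-methylcyclohexan-1-one, via bromomagnesium enolate 5 (not isolated)
Conditions: 4, Mg, THF, rt (Grignard reagent); CuBr·SMe2 (5 mol %), (R)-1-[(S)-2-(diphenylphosphino)ferrocenyl]ethyldicyclohexylphosphine (6 mol %), t-BuOMe, −75 °C, then 3; then monomeric CH2O in THF, −75 to −20 °C; aq. NH4Cl
Reagents that add atoms: formaldehyde, C=O
Why: Copper-catalysed asymmetric conjugate addition of the Grignard reagent to the alpha-methyl enone should set C9 under ligand control, and the magnesium enolate should then add to formaldehyde (aldol reaction) on the face anti to the new C9 substituent, which sets the quaternary C10 with the hydroxymethyl group (C1) trans to the side chain and the methyl group (C20) cis to it.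

Step 4
Reactants: 6 (2S,3R)-3-[2-(1,3-dioxolan-2-yl)ethyl]-2-(hydroxymethyl)-4,4-dimethoxy-2-methylcyclohexan-1-one
Product: 7 (1S,2R)-2-[2-(1,3-dioxolan-2-yl)ethyl]-3,3-dimethoxy-1-methyl-6-oxocyclohexane-1-carbaldehyde
Conditions: Dess–Martin periodinane, NaHCO3, CH2Cl2, 0 °C to rt
Reagents that add atoms: none
Why: Dess–Martin oxidation of the primary alcohol under buffered, base-free conditions should give the aldehyde without retro-aldol loss of formaldehyde; C10 is quaternary, so the 1,3-keto aldehyde cannot enolise between its carbonyl groups.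

Step 5
Reactants: 8 triethyl phosphonoacetate; 9 ethenyl(triphenyl)phosphonium bromide
Product: 10 [3-(diethoxyphosphoryl)-4-ethoxy-4-oxobutyl]triphenylphosphonium bromide (racemic)
Conditions: Cs2CO3 (0.1 equiv), MeCN, 40 °C
Reagents that add atoms: none
Why: Base-catalysed conjugate (Michael) addition of the phosphonoacetate carbanion to the vinylphosphonium salt, the first stage of the Schweizer reaction, should give a three-carbon reagent (C2–C3–C4 with C19 as the ester) that bears an olefinating phosphorus group on C2 and on C4; the new stereocentre is lost later and is left racemic.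

Step 6
Reactants: 7 (1S,2R)-2-[2-(1,3-dioxolan-2-yl)ethyl]-3,3-dimethoxy-1-methyl-6-oxocyclohexane-1-carbaldehyde; 10 [3-(diethoxyphosphoryl)-4-ethoxy-4-oxobutyl]triphenylphosphonium bromide
Product: 12 ethyl (4aR,5R)-5-[2-(1,3-dioxolan-2-yl)ethyl]-6,6-dimethoxy-4a-methyl-2,4a,5,6,7,8-hexahydronaphthalene-1-carboxylate, via Wittig adduct 11 (not isolated)
Conditions: 10 (1.1 equiv), KN(SiMe3)2 (2.2 equiv), THF, −78 to 0 °C; then 7, −78 °C to rt, then 50 °C
Reagents that add atoms: none
Why: Proposed new method: two equivalents of KN(SiMe3)2 should turn 10 into a dianion in which the non-stabilised ylide carbon C2 is far more nucleophilic than the hindered phosphonate-stabilised carbanion C4, so that at −78 °C C2 alone adds to the aldehyde C1 (Z-selective Wittig olefination, C1=C2) and C4 is thereby placed next to the C5 ketone, which it olefinates intramolecularly on warming (Horner–Wadsworth–Emmons, C4=C5). The closest known reactions are the chemoselective Wittig olefination of an aldehyde beside a ketone, the ring-closing Horner–Wadsworth–Emmons reaction of phosphonoacetates with ketones and the double Wittig cyclisation of bis-ylides with dialdehydes; their union in one reagent on a 1,3-keto aldehyde is the new element. Ring A is closed by 6-exo-trig attack of the C4 carbanion on the C5 carbonyl carbon, and the cis C1=C2 bond made in the first stage holds the two reacting ends together. No stereocentre is formed: C9 and C10 cannot epimerise (C10 is quaternary, C9 is not alpha to a carbonyl group) and both new double bonds are fixed as ring double bonds. The step needs the pairing ylide/aldehyde and phosphonate/ketone and Z geometry at C1=C2; the first is secured by the reactivity gap between the two carbanions and between the aldehyde and the alpha-quaternary ketone, the second by lithium-free ylide conditions. The C4 carbanion is too weak a base to enolise the ketone at C6, so that it adds to the carbonyl group instead.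

Step 7
Reactants: 12 ethyl (4aR,5R)-5-[2-(1,3-dioxolan-2-yl)ethyl]-6,6-dimethoxy-4a-methyl-2,4a,5,6,7,8-hexahydronaphthalene-1-carboxylate
Product: 13 ethyl (4aR,5R)-5-[2-(1,3-dioxolan-2-yl)ethyl]-6,6-dimethoxy-4a-methyl-2,3,4,4a,5,6,7,8-octahydronaphthalene-1-carboxylate
Conditions: H2 (1 atm), RhCl(PPh3)3 (5 mol %), benzene–EtOH, rt
Reagents that add atoms: none
Why: Catalytic hydrogenation with Wilkinson's catalyst should saturate only the cis-disubstituted C1=C2 bond, since the tetrasubstituted ester-conjugated C4=C5 bond is inert to this catalyst, and it removes the doubly allylic C3 position before the strongly basic reduction.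

Step 8
Reactants: 13 ethyl (4aR,5R)-5-[2-(1,3-dioxolan-2-yl)ethyl]-6,6-dimethoxy-4a-methyl-2,3,4,4a,5,6,7,8-octahydronaphthalene-1-carboxylate
Product: 15 ethyl (1S,4aS,5R,8aR)-5-[2-(1,3-dioxolan-2-yl)ethyl]-6,6-dimethoxy-1,4a-dimethyldecahydronaphthalene-1-carboxylate, via lithium ester enolate 14 (not isolated)
Conditions: Li (2.2 equiv), NH3 (l), THF, t-BuOH (1.0 equiv), −78 °C; then MeI, −78 to −33 °C
Reagents that add atoms: iodomethane, CI
Why: Dissolving-metal reduction of the alpha,beta-unsaturated ester (reductive alkylation) should protonate C5 axially to give the trans-fused lithium enolate (5α-H, anti to the C10 methyl group), and methyl iodide should then attack C4 from the α face, opposite the syn-axial C10 methyl group, which makes C18 equatorial and the C19 ester axial (β).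

Step 9
Reactants: 15 ethyl (1S,4aS,5R,8aR)-5-[2-(1,3-dioxolan-2-yl)ethyl]-6,6-dimethoxy-1,4a-dimethyldecahydronaphthalene-1-carboxylate
Product: 16 ethyl (1S,4aS,5R,8aR)-5-[2-(1,3-dioxolan-2-yl)ethyl]-1,4a-dimethyl-6-oxodecahydronaphthalene-1-carboxylate
Conditions: AcOH–THF–H2O (3:1:1), rt
Reagents that add atoms: water, O
Why: Mild acid hydrolysis should cleave the acyclic dimethyl ketal of the ring ketone much faster than the cyclic acetal of the side-chain aldehyde (ketal hydrolysis), so that the C8 ketone is freed while C13 stays masked and a 1,5-keto aldehyde, which would close by aldol reaction, never forms.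

Step 10
Reactants: 16 ethyl (1S,4aS,5R,8aR)-5-[2-(1,3-dioxolan-2-yl)ethyl]-1,4a-dimethyl-6-oxodecahydronaphthalene-1-carboxylate
Product: 17 ethyl (1S,4aR,5S,8aR)-5-[2-(1,3-dioxolan-2-yl)ethyl]-1,4a-dimethyl-6-methylidenedecahydronaphthalene-1-carboxylate
Conditions: Ph3PCH3Br, KOt-Bu, toluene, 80 °C
Reagents that add atoms: methyltriphenylphosphonium bromide, C[P+](c1ccccc1)(c1ccccc1)c1ccccc1.[Br-]
Why: Wittig methylenation of the C8 ketone should give the exocyclic C8=C17 alkene; the only epimerisable centre, C9, already carries its side chain in the stable equatorial position.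

Step 11
Reactants: 17 ethyl (1S,4aR,5S,8aR)-5-[2-(1,3-dioxolan-2-yl)ethyl]-1,4a-dimethyl-6-methylidenedecahydronaphthalene-1-carboxylate
Product: 18 ethyl (1R,2R,4aR,5S,8aS)-1-[2-(1,3-dioxolan-2-yl)ethyl]-5,8a-dimethyloctahydro-1H-spiro[naphthalene-2,2'-oxirane]-5-carboxylate (the 8α,17-epoxide)
Conditions: mCPBA, NaHCO3, CH2Cl2, 0 °C
Reagents that add atoms: 3-chloroperoxybenzoic acid, OOC(=O)c1cccc(Cl)c1
Why: Prilezhaev epoxidation of the exocyclic alkene should take place on the α face, because the β face is screened by the syn-axial C10 methyl group, and so places the oxirane oxygen α on C8.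

Step 12
Reactants: 18 ethyl (1R,2R,4aR,5S,8aS)-1-[2-(1,3-dioxolan-2-yl)ethyl]-5,8a-dimethyloctahydro-1H-spiro[naphthalene-2,2'-oxirane]-5-carboxylate
Product: 19 (1R,2R,4aR,5S,8aS)-1-[2-(1,3-dioxolan-2-yl)ethyl]-5-(hydroxymethyl)-2,5,8a-trimethyldecahydronaphthalen-2-ol
Conditions: LiAlH4, THF, reflux; then aq. NaOH work-up
Reagents that add atoms: none
Why: Hydride reduction should open the spiro-epoxide by SN2 attack at the unhindered C17 methylene, which gives the tertiary 8α-alcohol with C17 as the β-methyl group (C8 retains its configuration), and reduce the hindered axial ester to the primary C19 alcohol in the same operation.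

Step 13
Reactants: 19 (1R,2R,4aR,5S,8aS)-1-[2-(1,3-dioxolan-2-yl)ethyl]-5-(hydroxymethyl)-2,5,8a-trimethyldecahydronaphthalen-2-ol
Product: 20 (4aR,6aR,7S,10aS,10bR)-7-(hydroxymethyl)-4a,7,10a-trimethyldodecahydro-1H-benzo[f]chromen-3-ol (lactol; both C3 epimers)
Conditions: 1 M HCl, THF, rt
Reagents that add atoms: water, O
Why: Acid-catalysed acetal hydrolysis should free the C13 aldehyde, which is captured reversibly by the 8α-hydroxyl group as a six-membered lactol; no alkene or epoxide is present at this stage, so that the acid has nothing else to attack.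

Step 14
Reactants: 20 (4aR,6aR,7S,10aS,10bR)-7-(hydroxymethyl)-4a,7,10a-trimethyldodecahydro-1H-benzo[f]chromen-3-ol
Product: 21 (1R,2R,4aR,5S,8aS)-1-(but-3-yn-1-yl)-5-(hydroxymethyl)-2,5,8a-trimethyldecahydronaphthalen-2-ol
Conditions: dimethyl (1-diazo-2-oxopropyl)phosphonate, K2CO3, MeOH, rt
Reagents that add atoms: dimethyl (1-diazo-2-oxopropyl)phosphonate, COP(=O)(OC)C(=[N+]=[N-])C(C)=O
Why: Seyferth–Gilbert homologation with the Ohira–Bestmann reagent should act on the open hydroxy aldehyde form of the lactol and give the terminal alkyne C13≡C14, because 1,2-hydrogen shift in the alkylidene carbene is faster than insertion into the hydroxyl groups.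

Step 15
Reactants: 21 (1R,2R,4aR,5S,8aS)-1-(but-3-yn-1-yl)-5-(hydroxymethyl)-2,5,8a-trimethyldecahydronaphthalen-2-ol
Product: 22 (1R,2R,4aR,5S,8aS)-5-(hydroxymethyl)-2,5,8a-trimethyl-1-(3-methylidenepent-4-en-1-yl)decahydronaphthalen-2-ol (labda-13(16),14-diene-8α,19-diol)
Conditions: ethylene (1 atm), second-generation Grubbs catalyst RuCl2(=CHPh)(PCy3)(H2IMes) (5 mol %), CH2Cl2, 40 °C
Reagents that add atoms: ethylene, C=C
Why: Enyne cross-metathesis of the terminal alkyne with ethylene should give the 2-substituted buta-1,3-diene (C13=C16 and C14=C15) with every atom of both partners retained, and the ruthenium carbene tolerates the two free hydroxyl groups.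

Step 16
Reactants: 22 (1R,2R,4aR,5S,8aS)-5-(hydroxymethyl)-2,5,8a-trimethyl-1-(3-methylidenepent-4-en-1-yl)decahydronaphthalen-2-ol; 23 (E)-4-acetoxycinnamic acid
Product: 24 8α-hydroxylabda-13(16),14-dien-19-yl (E)-3-(4-acetoxyphenyl)prop-2-enoate
Conditions: 23, N-(3-dimethylaminopropyl)-N'-ethylcarbodiimide hydrochloride (EDC·HCl), DMAP, CH2Cl2, 0 °C to rt
Reagents that add atoms: none
Why: Carbodiimide (Steglich) esterification should acylate only the primary C19 alcohol, since the tertiary C8 alcohol is too hindered, and the E double bond is brought in with the acid.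

Step 17
Reactants: 24 8α-hydroxylabda-13(16),14-dien-19-yl (E)-3-(4-acetoxyphenyl)prop-2-enoate
Product: 25 8α-hydroxylabda-13(16),14-dien-19-yl p-hydroxycinnamate
Conditions: K2CO3 (0.2 equiv), MeOH, 0 °C
Reagents that add atoms: none
Why: Base-catalysed methanolysis (transesterification) should remove the phenolic acetate, an activated aryl ester, much faster than it attacks the hindered neopentyl-type cinnamate, which frees the phenol and gives the target.

**Compound list**

1 | 4-methoxy-2-methylphenol | COc1ccc(O)c(C)c1 | starting material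
2 | 4,4-dimethoxy-2-methylcyclohexa-2,5-dien-1-one | COC1(OC)C=CC(=O)C(C)=C1 | intermediate
3 | 4,4-dimethoxy-2-methylcyclohex-2-en-1-one | COC1(OC)CCC(=O)C(C)=C1 | intermediate
4 | 2-(2-bromoethyl)-1,3-dioxolane | BrCCC1OCCO1 | starting material
5 | bromomagnesium enolate of (3R)-3-[2-(1,3-dioxolan-2-yl)ethyl]-4,4-dimethoxy-2-methylcyclohexan-1-one | C1COC(O1)CC[C@@H]1C(C)=C(O[Mg]Br)CCC1(OC)OC | intermediate
6 | (2S,3R)-3-[2-(1,3-dioxolan-2-yl)ethyl]-2-(hydroxymethyl)-4,4-dimethoxy-2-methylcyclohexan-1-one | C1COC(O1)CC[C@@H]1[C@@](C)(CO)C(=O)CCC1(OC)OC | intermediate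
7 | (1S,2R)-2-[2-(1,3-dioxolan-2-yl)ethyl]-3,3-dimethoxy-1-methyl-6-oxocyclohexane-1-carbaldehyde | C1COC(O1)CC[C@@H]1[C@@](C)(C=O)C(=O)CCC1(OC)OC | intermediate
8 | triethyl phosphonoacetate | CCOC(=O)CP(=O)(OCC)OCC | starting material
9 | ethenyl(triphenyl)phosphonium bromide | C=C[P+](c1ccccc1)(c1ccccc1)c1ccccc1.[Br-] | starting material
10 | [3-(diethoxyphosphoryl)-4-ethoxy-4-oxobutyl]triphenylphosphonium bromide (racemic) | CCOC(=O)C(CC[P+](c1ccccc1)(c1ccccc1)c1ccccc1)P(=O)(OCC)OCC.[Br-] | intermediate
11 | potassium C2-carbanion of ethyl (4Z)-2-(diethoxyphosphoryl)-5-[(1R,2R)-2-[2-(1,3-dioxolan-2-yl)ethyl]-3,3-dimethoxy-1-methyl-6-oxocyclohexyl]pent-4-enoate | C1COC(O1)CC[C@@H]1[C@@](C)(/C=C\C[C-](C(=O)OCC)P(=O)(OCC)OCC)C(=O)CCC1(OC)OC.[K+] | intermediate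
12 | ethyl (4aR,5R)-5-[2-(1,3-dioxolan-2-yl)ethyl]-6,6-dimethoxy-4a-methyl-2,4a,5,6,7,8-hexahydronaphthalene-1-carboxylate | C1COC(O1)CC[C@@H]1[C@@]2(C)C=CCC(C(=O)OCC)=C2CCC1(OC)OC | intermediate
13 | ethyl (4aR,5R)-5-[2-(1,3-dioxolan-2-yl)ethyl]-6,6-dimethoxy-4a-methyl-2,3,4,4a,5,6,7,8-octahydronaphthalene-1-carboxylate | C1COC(O1)CC[C@@H]1[C@@]2(C)CCCC(C(=O)OCC)=C2CCC1(OC)OC | intermediate
14 | lithium enolate (O-lithio ketene acetal, geometry not defined) of ethyl (4aS,5R,8aR)-5-[2-(1,3-dioxolan-2-yl)ethyl]-6,6-dimethoxy-4a-methyldecahydronaphthalene-1-carboxylate | C1COC(O1)CC[C@@H]1[C@@]2(C)CCCC(=C(O[Li])OCC)[C@@H]2CCC1(OC)OC | intermediate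
15 | ethyl (1S,4aS,5R,8aR)-5-[2-(1,3-dioxolan-2-yl)ethyl]-6,6-dimethoxy-1,4a-dimethyldecahydronaphthalene-1-carboxylate | C1COC(O1)CC[C@@H]1[C@@]2(C)CCC[C@](C)(C(=O)OCC)[C@@H]2CCC1(OC)OC | intermediate
16 | ethyl (1S,4aS,5R,8aR)-5-[2-(1,3-dioxolan-2-yl)ethyl]-1,4a-dimethyl-6-oxodecahydronaphthalene-1-carboxylate | C1COC(O1)CC[C@@H]1[C@@]2(C)CCC[C@](C)(C(=O)OCC)[C@@H]2CCC1=O | intermediate
17 | ethyl (1S,4aR,5S,8aR)-5-[2-(1,3-dioxolan-2-yl)ethyl]-1,4a-dimethyl-6-methylidenedecahydronaphthalene-1-carboxylate | C1COC(O1)CC[C@@H]1[C@@]2(C)CCC[C@](C)(C(=O)OCC)[C@@H]2CCC1=C | intermediate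
18 | ethyl (1R,2R,4aR,5S,8aS)-1-[2-(1,3-dioxolan-2-yl)ethyl]-5,8a-dimethyloctahydro-1H-spiro[naphthalene-2,2'-oxirane]-5-carboxylate (8α,17-epoxide) | C1COC(O1)CC[C@@H]1[C@@]2(C)CCC[C@](C)(C(=O)OCC)[C@@H]2CC[C@]13CO3 | intermediate
19 | (1R,2R,4aR,5S,8aS)-1-[2-(1,3-dioxolan-2-yl)ethyl]-5-(hydroxymethyl)-2,5,8a-trimethyldecahydronaphthalen-2-ol | C1COC(O1)CC[C@@H]1[C@@]2(C)CCC[C@](C)(CO)[C@@H]2CC[C@@]1(C)O | intermediate
20 | (4aR,6aR,7S,10aS,10bR)-7-(hydroxymethyl)-4a,7,10a-trimethyldodecahydro-1H-benzo[f]chromen-3-ol (both C3 epimers) | OC1CC[C@@H]2[C@@]3(C)CCC[C@](C)(CO)[C@@H]3CC[C@@]2(C)O1 | intermediate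
21 | (1R,2R,4aR,5S,8aS)-1-(but-3-yn-1-yl)-5-(hydroxymethyl)-2,5,8a-trimethyldecahydronaphthalen-2-ol | C#CCC[C@@H]1[C@@]2(C)CCC[C@](C)(CO)[C@@H]2CC[C@@]1(C)O | intermediate
22 | (1R,2R,4aR,5S,8aS)-5-(hydroxymethyl)-2,5,8a-trimethyl-1-(3-methylidenepent-4-en-1-yl)decahydronaphthalen-2-ol (labda-13(16),14-diene-8α,19-diol) | C=CC(=C)CC[C@@H]1[C@@]2(C)CCC[C@](C)(CO)[C@@H]2CC[C@@]1(C)O | intermediate
23 | (E)-4-acetoxycinnamic acid | CC(=O)Oc1ccc(/C=C/C(=O)O)cc1 | starting material
24 | 8α-hydroxylabda-13(16),14-dien-19-yl (E)-3-(4-acetoxyphenyl)prop-2-enoate | C=CC(=C)CC[C@@H]1[C@@]2(C)CCC[C@](C)(COC(=O)/C=C/c3ccc(OC(C)=O)cc3)[C@@H]2CC[C@@]1(C)O | intermediate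
25 | 8α-hydroxylabda-13(16),14-dien-19-yl p-hydroxycinnamate | C=CC(=C)CC[C@@H]1[C@@]2(C)CCC[C@](C)(COC(=O)/C=C/c3ccc(O)cc3)[C@@H]2CC[C@@]1(C)O | target

**Step count and risks**

Total step count: 17. Longest linear sequence: 16 (steps 1–4 and 6–17); step 5 is a one-step side branch that makes the annulation reagent.

Steps most likely to fail:

1. Step 6 (the step that carries the new-method label). The two carbanions of the reagent may pair wrongly with the two carbonyl groups (the phosphonate carbanion adding to the aldehyde), the Wittig stage may lose its Z selectivity so that the chain cannot reach the ketone, or the hindered ketone may resist the ring-closing olefination. The fallback uses known reactions and makes the two bonds in separate steps; it sets out from 7 and comes back at 12. Chemoselective Wittig methylenation of the aldehyde of 7 (Ph3PCH3Br, KN(SiMe3)2, THF, −78 °C) should give (2R,3R)-3-[2-(1,3-dioxolan-2-yl)ethyl]-2-ethenyl-4,4-dimethoxy-2-methylcyclohexan-1-one F1. Aldol addition of the lithium enolate of ethyl pent-4-enoate (LiN(i-Pr)2, THF, −78 °C, with CeCl3 if the ketone enolises) to the C5 ketone should give the β-hydroxy ester F2 (C4–C5 bond; the epimers at the two new centres need not be separated, because both centres are made planar or reset later). Ring-closing metathesis of the C10 vinyl group with the allyl group (second-generation Grubbs catalyst RuCl2(=CHPh)(PCy3)(H2IMes), CH2Cl2, 40 °C) should give the ring A cyclohexene F3 (C1=C2 bond). Dehydration of the tertiary alcohol (SOCl2, pyridine, then DBU to move the new double bond into conjugation with the ester) returns to 12.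

2. Step 3. The catalyst may discriminate poorly between the enone faces at this trisubstituted, ketal-flanked enone, the Grignard reagent may add to the carbonyl group or enolise the ketone, or the aldol adduct may lose formaldehyde again on work-up. The fallback replaces this by the desymmetrisation of a prochiral dienone, a better-precedented asymmetric conjugate addition; it sets out from 4 (with commercial 4,4-dimethoxycyclohexa-2,5-dien-1-one) and comes back at 6. The Grignard reagent from 4 and ZnCl2 (0.5 equiv; magnesium salts removed with 1,4-dioxane) should give bis[2-(1,3-dioxolan-2-yl)ethyl]zinc F4. Its copper-catalysed addition (Cu(OTf)2, chiral phosphoramidite ligand, toluene, −25 °C) to the dienone should give (5R)-5-[2-(1,3-dioxolan-2-yl)ethyl]-4,4-dimethoxycyclohex-2-en-1-one F5. This enone can be deprotonated only at C10, so LiN(i-Pr)2 then MeI should give the 6-methyl enone F6, and LiN(i-Pr)2 then monomeric CH2O, again anti to the C9 substituent, the hydroxymethyl enone F7. Hydrogenation of the enone double bond (H2, Pd/C, EtOAc) returns to 6.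

3. Step 8. The ester may be over-reduced, the enolate may be methylated incompletely or on oxygen, or the protonation at C5 may not be face-selective enough. The fallback alkylates first and reduces second; it sets out from 13 and comes back at 15. Gamma-deprotonation at C6 (LiN(i-Pr)2, THF–HMPA, −78 °C) and alpha-methylation of the dienolate with MeI, from the α face as in the main route, should give the deconjugated C5=C6 ester F8 (deconjugative alkylation). Hydrogen-atom-transfer hydrogenation of the trisubstituted alkene (Mn(dpm)3 [tris(dipivaloylmethanato)manganese], PhSiH3, t-BuOOH, i-PrOH), which delivers the thermodynamically preferred trans ring fusion, returns to 15.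

Further compounds
F1 | step 6 | (2R,3R)-3-[2-(1,3-dioxolan-2-yl)ethyl]-2-ethenyl-4,4-dimethoxy-2-methylcyclohexan-1-one | C1COC(O1)CC[C@@H]1[C@@](C)(C=C)C(=O)CCC1(OC)OC
F2 | step 6 | ethyl 2-[(2R,3R)-3-[2-(1,3-dioxolan-2-yl)ethyl]-2-ethenyl-1-hydroxy-4,4-dimethoxy-2-methylcyclohexyl]pent-4-enoate (epimers at the two new centres) | C1COC(O1)CC[C@@H]1[C@@](C)(C=C)C(O)(C(CC=C)C(=O)OCC)CCC1(OC)OC
F3 | step 6 | ethyl (4aR,5R)-5-[2-(1,3-dioxolan-2-yl)ethyl]-8a-hydroxy-6,6-dimethoxy-4a-methyl-1,2,4a,5,6,7,8,8a-octahydronaphthalene-1-carboxylate (epimers at C1 and C8a) | C1COC(O1)CC[C@@H]1[C@@]2(C)C=CCC(C(=O)OCC)C2(O)CCC1(OC)OC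
F4 | step 3 | bis[2-(1,3-dioxolan-2-yl)ethyl]zinc | C1COC(O1)CC[Zn]CCC1OCCO1
F5 | step 3 | (5R)-5-[2-(1,3-dioxolan-2-yl)ethyl]-4,4-dimethoxycyclohex-2-en-1-one | C1COC(O1)CC[C@@H]1CC(=O)C=CC1(OC)OC
F6 | step 3 | (5R,6R)-5-[2-(1,3-dioxolan-2-yl)ethyl]-4,4-dimethoxy-6-methylcyclohex-2-en-1-one | C1COC(O1)CC[C@@H]1[C@@H](C)C(=O)C=CC1(OC)OC
F7 | step 3 | (5R,6S)-5-[2-(1,3-dioxolan-2-yl)ethyl]-6-(hydroxymethyl)-4,4-dimethoxy-6-methylcyclohex-2-en-1-one | C1COC(O1)CC[C@@H]1[C@@](C)(CO)C(=O)C=CC1(OC)OC
F8 | step 8 | ethyl (1S,4aR,5R)-5-[2-(1,3-dioxolan-2-yl)ethyl]-6,6-dimethoxy-1,4a-dimethyl-1,2,3,4,4a,5,6,7-octahydronaphthalene-1-carboxylate | C1COC(O1)CC[C@@H]1[C@@]2(C)CCC[C@](C)(C(=O)OCC)C2=CCC1(OC)OC
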